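**Plan**

- Cuts: in each half the C4–C4a bond (to an aryl oxiranylmethyl ether) and then O1–C2. The upper (gallocatechin, 2,3-trans) half goes back to 3,5-bis(benzyloxy)phenol plus a trans-2,3-epoxy cinnamyl alcohol, the lower (epigallocatechin, 2,3-cis) half to a resorcinol ring plus an erythro epoxy alcohol. The diaryl ether O–C7 is cut to a 2,6-bis(benzyloxy)phenol and 5-bromoresorcinol.
- Forward order: diaryl ether (Ullmann coupling), lower ring C (Mitsunobu, then oxirane–arene closure), three-carbon chain on ring B of the upper half, upper ring C last (step 16), then one hydrogenolysis.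
- Enabling feature: in the upper half C4 is a CH2 bonded to C4a of the phloroglucinol-type ring A. C4a is ortho to the pyran oxygen O1 (on C8a) and ortho/para to O5 and O7, and in the open 3,5-bis(benzyloxy)phenyl ether the two carbons ortho to O1 are equivalent. An oxirane across C3–C4 can therefore be opened at C4 by ring A with no site question, while C3 keeps its oxygen.
- Stereochemistry: all four centres come from two Sharpless epoxidations with L-(+)-diisopropyl tartrate. Upper C2/C3: (2S,3S)-epoxy alcohol, phenoxide inversion at the benzylic carbon gives 2,3-trans. Lower C2/C3: kinetic resolution of an aryl vinyl carbinol (erythro epoxy alcohol), Mitsunobu inversion gives 2,3-cis.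
- Helpers: two bromine atoms (later C6 and C8 of the lower ring A) leave only one ring carbon free for the first closure and keep that ring inert in the second; they leave with the benzyl groups in the last step.

Key step: step 16

Remark: 1, 3, 16 and all reagents are taken as bought. Flavan numbering (O1, C2, C3, C4, C4a, C5 to C8, C8a; ring A fused, ring B on C2, ring C the pyran) is used for both halves.
Shorthand: ArL = 3,5-bis(benzyloxy)-4-({(2R,3R)-3,5-bis(benzyloxy)-6,8-dibromo-2-[3,4,5-tris(benzyloxy)phenyl]-3,4-dihydro-2H-chromen-7-yl}oxy)phenyl, the aryl group of aldehyde 12.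

**Route**

Step 1
Reactants: 1 3,4,5-tris(benzyloxy)benzaldehyde
Product: 2 3,5-bis(benzyloxy)-4-hydroxybenzaldehyde
Conditions: LiCl (3 equiv), DMF, 130 °C; aq. HCl work-up
Reagents that add atoms: none
Why: Nucleophilic dealkylation by chloride (SN2 at the benzylic CH2) should take only the 4-O-benzyl group, whose phenoxide is conjugated with the para formyl group and is the best leaving group, as in the para-selective LiCl/DMF dealkylation of 3,4,5-trialkoxybenzaldehydes.

Step 2
Reactants: 3 5-bromobenzene-1,3-diol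
Product: 4 1-bromo-3,5-bis(prop-2-en-1-yloxy)benzene
Conditions: allyl bromide (2.4 equiv), K2CO3, acetone, reflux
Reagents that add atoms: allyl bromide, C=CCBr
Why: Williamson O-alkylation of both phenols gives allyl ethers that survive the coupling base and can be removed later without touching benzyl ethers or the aldehyde.

Step 3
Reactants: 2 3,5-bis(benzyloxy)-4-hydroxybenzaldehyde; 4 1-bromo-3,5-bis(prop-2-en-1-yloxy)benzene
Product: 5 3,5-bis(benzyloxy)-4-[3,5-bis(prop-2-en-1-yloxy)phenoxy]benzaldehyde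
Conditions: CuI (10 mol %), picolinic acid (20 mol %), K3PO4 (2 equiv), DMSO, 90 °C
Reagents that add atoms: none
Why: Ullmann-type copper-catalysed O-arylation under conditions used for di-ortho-substituted phenols should join the hindered phenoxide to the aryl bromide, whose two ortho positions are unsubstituted.

Step 4
Reactants: 5 3,5-bis(benzyloxy)-4-[3,5-bis(prop-2-en-1-yloxy)phenoxy]benzaldehyde
Product: 6 3,5-bis(benzyloxy)-4-(3,5-dihydroxyphenoxy)benzaldehyde
Conditions: Pd(PPh3)4 (5 mol %), K2CO3, MeOH, 60 °C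
Reagents that add atoms: none
Why: Zerovalent palladium ionises the aryl allyl ethers to allyl complexes that methanol captures (Tsuji–Trost de-allylation), which should free the symmetric resorcinol while benzyl ethers and the aldehyde stay.

Step 5
Reactants: 6 3,5-bis(benzyloxy)-4-(3,5-dihydroxyphenoxy)benzaldehyde
Product: 7 3,5-bis(benzyloxy)-4-(2,6-dibromo-3,5-dihydroxyphenoxy)benzaldehyde
Conditions: NBS (2.05 equiv), MeCN, −20 → 0 °C
Reagents that add atoms: N-bromosuccinimide, O=C1CCC(=O)N1Br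
Why: Electrophilic bromination should go para to each hydroxyl, onto the two carbons that flank the aryloxy group, which leaves only the carbon between the two hydroxyls free; ring B is deactivated by its formyl group.

Step 6
Reactants: 1 3,4,5-tris(benzyloxy)benzaldehyde
Product: 8 rac-1-[3,4,5-tris(benzyloxy)phenyl]prop-2-en-1-ol
Conditions: CH2=CHMgBr, THF, −78 → 0 °C; aq. NH4Cl
Reagents that add atoms: vinylmagnesium bromide, C=C[Mg]Br
Why: Grignard 1,2-addition to the aldehyde gives the racemic aryl vinyl carbinol needed for the kinetic resolution.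

Step 7
Reactants: 8 rac-1-[3,4,5-tris(benzyloxy)phenyl]prop-2-en-1-ol
Product: 9 (S)-[(2R)-oxiran-2-yl][3,4,5-tris(benzyloxy)phenyl]methanol
Conditions: Ti(OiPr)4 (10 mol %), L-(+)-diisopropyl tartrate (15 mol %), t-BuOOH (0.55 equiv), 4 Å MS, CH2Cl2, −20 °C
Reagents that add atoms: tert-butyl hydroperoxide, CC(C)(C)OO
Why: In the Sharpless kinetic resolution with L-(+)-tartrate the (R)-carbinol should be epoxidised much faster than the (S)-carbinol and give the erythro epoxy alcohol, so the catalyst sets both centres of 9 (the carbinol descriptor changes from R to S only because the oxirane carbon outranks the aryl group) and (S)-8 stays behind.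

Step 8
Reactants: 7 3,5-bis(benzyloxy)-4-(2,6-dibromo-3,5-dihydroxyphenoxy)benzaldehyde (2 equiv); 9 (S)-[(2R)-oxiran-2-yl][3,4,5-tris(benzyloxy)phenyl]methanol
Product: 10 3,5-bis(benzyloxy)-4-[2,6-dibromo-3-hydroxy-5-({(R)-[(2R)-oxiran-2-yl][3,4,5-tris(benzyloxy)phenyl]methyl}oxy)phenoxy]benzaldehyde
Conditions: PPh3, diisopropyl azodicarboxylate, THF–toluene, 0 °C → rt
Reagents that add atoms: none
Why: The Mitsunobu reaction displaces the activated carbinol by the bromine-acidified phenol with inversion (S to R), which gives the threo ether needed for the 2,3-cis ring; the two hydroxyls of 7 are equivalent, and its excess (recovered) should hold the reaction at the mono-ether.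

Step 9
Reactants: 10 3,5-bis(benzyloxy)-4-[2,6-dibromo-3-hydroxy-5-({(R)-[(2R)-oxiran-2-yl][3,4,5-tris(benzyloxy)phenyl]methyl}oxy)phenoxy]benzaldehyde
Product: 11 3,5-bis(benzyloxy)-4-({(2R,3R)-6,8-dibromo-3,5-dihydroxy-2-[3,4,5-tris(benzyloxy)phenyl]-3,4-dihydro-2H-chromen-7-yl}oxy)benzaldehyde
Conditions: BF3·OEt2 (30 mol %), CH2Cl2–(CF3)2CHOH 4:1, 0.01 M, −20 → 0 °C
Reagents that add atoms: none
Why: In an intramolecular Friedel–Crafts epoxy–arene cyclisation the only unsubstituted ring carbon, ortho to both the ether oxygen and the free hydroxyl, should open the oxirane at its CH2 end (6-endo-tet), and since C3 keeps its C–O bond the threo ether gives the 2,3-cis chroman-3-ol.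

Step 10
Reactants: 11 3,5-bis(benzyloxy)-4-({(2R,3R)-6,8-dibromo-3,5-dihydroxy-2-[3,4,5-tris(benzyloxy)phenyl]-3,4-dihydro-2H-chromen-7-yl}oxy)benzaldehyde
Product: 12 3,5-bis(benzyloxy)-4-({(2R,3R)-3,5-bis(benzyloxy)-6,8-dibromo-2-[3,4,5-tris(benzyloxy)phenyl]-3,4-dihydro-2H-chromen-7-yl}oxy)benzaldehyde
Conditions: NaH (2.5 equiv), BnBr (2.5 equiv), Bu4NI (cat.), DMF, 0 °C → rt
Reagents that add atoms: benzyl bromide, BrCc1ccccc1
Why: Williamson benzylation of the phenol and the secondary alcohol puts every hydroxyl of the lower half under the one protecting group that the last step removes.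

Step 11
Reactants: 12 3,5-bis(benzyloxy)-4-({(2R,3R)-3,5-bis(benzyloxy)-6,8-dibromo-2-[3,4,5-tris(benzyloxy)phenyl]-3,4-dihydro-2H-chromen-7-yl}oxy)benzaldehyde
Product: 13 ethyl (2E)-3-ArL-prop-2-enoate
Conditions: (EtO)2P(O)CH2CO2Et, NaH, THF, 0 °C → rt
Reagents that add atoms: triethyl phosphonoacetate, CCOC(=O)CP(=O)(OCC)OCC
Why: Horner–Wadsworth–Emmons olefination of the aryl aldehyde with a stabilised phosphonate should give the E-enoate.

Step 12
Reactants: 13 ethyl (2E)-3-ArL-prop-2-enoate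
Product: 14 (2E)-3-ArL-prop-2-en-1-ol
Conditions: i-Bu2AlH (2.5 equiv), CH2Cl2, −78 °C
Reagents that add atoms: none
Why: 1,2-Reduction of the enoate by the aluminium hydride gives the E-allylic alcohol without touching aryl bromides or benzyl ethers.

Step 13
Reactants: 14 (2E)-3-ArL-prop-2-en-1-ol
Product: 15 [(2S,3S)-3-ArL-oxiran-2-yl]methanol
Conditions: Ti(OiPr)4 (10 mol %), L-(+)-diisopropyl tartrate (12 mol %), t-BuOOH (2 equiv), 4 Å MS, CH2Cl2, −20 °C
Reagents that add atoms: tert-butyl hydroperoxide, CC(C)(C)OO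
Why: Sharpless asymmetric epoxidation of the E-allylic alcohol with L-(+)-tartrate should give the (2S,3S)-epoxy alcohol, so the catalyst sets the future C3 directly and the future C2 in the form that the next step inverts.

Step 14
Reactants: 15 [(2S,3S)-3-ArL-oxiran-2-yl]methanol; 16 3,5-bis(benzyloxy)phenol (1.5 equiv)
Product: 17 (2S,3R)-3-[3,5-bis(benzyloxy)phenoxy]-3-ArL-propane-1,2-diol
Conditions: NaOH (1.2 equiv), H2O–1,4-dioxane 1:4, 70 °C
Reagents that add atoms: none
Why: The phenoxide should open the 3-aryl-2,3-epoxy alcohol at the benzylic carbon by SN2 with inversion, the usual regiochemistry of aryloxide openings of 3-arylglycidols, and give the erythro aryl ether diol.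

Step 15
Reactants: 17 (2S,3R)-3-[3,5-bis(benzyloxy)phenoxy]-3-ArL-propane-1,2-diol
Product: 19 1,3-bis(benzyloxy)-5-{(R)-ArL[(2S)-oxiran-2-yl]methoxy}benzene, via primary tosylate 18 (not isolated)
Conditions: N-tosylimidazole (1.05 equiv), NaH (2.2 equiv), THF, 0 °C → rt
Reagents that add atoms: none
Why: Selective sulfonylation of the primary hydroxyl and 3-exo-tet closure by the secondary alkoxide form the terminal oxirane with retention at the carbinol carbon, whose C–O bond is not broken.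

Step 16
Reactants: 19 1,3-bis(benzyloxy)-5-{(R)-ArL[(2S)-oxiran-2-yl]methoxy}benzene
Product: 20 (2R,3S)-5,7-bis(benzyloxy)-2-ArL-3,4-dihydro-2H-chromen-3-ol
Conditions: BF3·OEt2 (10 mol %), (CF3)2CHOH–CH2Cl2 1:4, 0.01 M, −40 → 0 °C
Reagents that add atoms: none
Why: Hydrogen-bond and Lewis-acid activation of the oxirane lets the ring carbon ortho to the ether oxygen of the 3,5-bis(benzyloxy)phenoxy group attack the oxirane CH2 (the future C4), and loss of a proton from the arenium ion gives the chroman-3-ol, an intramolecular Friedel–Crafts epoxy–arene cyclisation of the kind that turns aryl oxiranylmethyl ethers into chroman-3-ols. One ring is closed, the upper pyran ring C, in the 6-endo-tet mode with respect to the oxirane. No stereocentre is formed: C2 is not involved and C3 keeps its C–O bond, so the erythro ether 19 can only give the 2,3-trans (2R,3S) ring. The step needs opening at CH2 (6-endo) and not at CH (5-exo), which the unhindered primary terminus and the aryloxy-bearing carbon next to the secondary oxirane carbon should secure, because they leave that carbon without cationic stabilisation. It needs no choice of site on the arene, since the two carbons ortho to the ether oxygen of the symmetric 3,5-dioxygenated ring are equivalent and each is ortho and para to a benzyloxy group, which makes this ring the best nucleophile present. The lower ring A cannot compete because C6 and C8 carry bromine, and either ring B could only close a five-membered ring in an endo mode.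

Step 17
Reactants: 20 (2R,3S)-5,7-bis(benzyloxy)-2-ArL-3,4-dihydro-2H-chromen-3-ol
Product: 21 (2R,3S)-2-[3,5-dihydroxy-4-({(2R,3R)-3,5-dihydroxy-2-(3,4,5-trihydroxyphenyl)-3,4-dihydro-2H-chromen-7-yl}oxy)phenyl]-3,4-dihydro-2H-chromene-3,5,7-triol
Conditions: H2 (1 atm), Pd(OH)2/C, NaOAc (2.5 equiv), THF–MeOH–H2O, rt
Reagents that add atoms: none
Why: Hydrogenolysis over palladium should cleave the nine benzyl ethers and both aryl–bromine bonds in one operation, with acetate buffering the hydrogen bromide, while the diaryl ether and both pyran C2–O1 bonds stay as in the usual debenzylation of flavan-3-ols.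

**Compound list**

1 | 3,4,5-tris(benzyloxy)benzaldehyde | O=Cc1cc(OCc2ccccc2)c(OCc2ccccc2)c(OCc2ccccc2)c1 | starting material
2 | 3,5-bis(benzyloxy)-4-hydroxybenzaldehyde | O=Cc1cc(OCc2ccccc2)c(O)c(OCc2ccccc2)c1 | intermediate
3 | 5-bromobenzene-1,3-diol | Oc1cc(O)cc(Br)c1 | starting material
4 | 1-bromo-3,5-bis(prop-2-en-1-yloxy)benzene | C=CCOc1cc(Br)cc(OCC=C)c1 | intermediate
5 | 3,5-bis(benzyloxy)-4-[3,5-bis(prop-2-en-1-yloxy)phenoxy]benzaldehyde | O=Cc1cc(OCc2ccccc2)c(Oc2cc(OCC=C)cc(OCC=C)c2)c(OCc2ccccc2)c1 | intermediate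
6 | 3,5-bis(benzyloxy)-4-(3,5-dihydroxyphenoxy)benzaldehyde | O=Cc1cc(OCc2ccccc2)c(Oc2cc(O)cc(O)c2)c(OCc2ccccc2)c1 | intermediate
7 | 3,5-bis(benzyloxy)-4-(2,6-dibromo-3,5-dihydroxyphenoxy)benzaldehyde | O=Cc1cc(OCc2ccccc2)c(Oc2c(Br)c(O)cc(O)c2Br)c(OCc2ccccc2)c1 | intermediate
8 | rac-1-[3,4,5-tris(benzyloxy)phenyl]prop-2-en-1-ol | OC(C=C)c1cc(OCc2ccccc2)c(OCc2ccccc2)c(OCc2ccccc2)c1 | intermediate
9 | (S)-[(2R)-oxiran-2-yl][3,4,5-tris(benzyloxy)phenyl]methanol | O[C@@H](c1cc(OCc2ccccc2)c(OCc2ccccc2)c(OCc2ccccc2)c1)[C@H]1CO1 | intermediate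
10 | 3,5-bis(benzyloxy)-4-[2,6-dibromo-3-hydroxy-5-({(R)-[(2R)-oxiran-2-yl][3,4,5-tris(benzyloxy)phenyl]methyl}oxy)phenoxy]benzaldehyde | O=Cc1cc(OCc2ccccc2)c(Oc2c(Br)c(O)cc(O[C@H](c3cc(OCc4ccccc4)c(OCc4ccccc4)c(OCc4ccccc4)c3)[C@H]3CO3)c2Br)c(OCc2ccccc2)c1 | intermediate
11 | 3,5-bis(benzyloxy)-4-({(2R,3R)-6,8-dibromo-3,5-dihydroxy-2-[3,4,5-tris(benzyloxy)phenyl]-3,4-dihydro-2H-chromen-7-yl}oxy)benzaldehyde | O=Cc1cc(OCc2ccccc2)c(Oc2c(Br)c(O)c3c(c2Br)O[C@H](c2cc(OCc4ccccc4)c(OCc4ccccc4)c(OCc4ccccc4)c2)[C@H](O)C3)c(OCc2ccccc2)c1 | intermediate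
12 | 3,5-bis(benzyloxy)-4-({(2R,3R)-3,5-bis(benzyloxy)-6,8-dibromo-2-[3,4,5-tris(benzyloxy)phenyl]-3,4-dihydro-2H-chromen-7-yl}oxy)benzaldehyde | O=Cc1cc(OCc2ccccc2)c(Oc2c(Br)c(OCc3ccccc3)c3c(c2Br)O[C@H](c2cc(OCc4ccccc4)c(OCc4ccccc4)c(OCc4ccccc4)c2)[C@H](OCc2ccccc2)C3)c(OCc2ccccc2)c1 | intermediate
13 | ethyl (2E)-3-ArL-prop-2-enoate | CCOC(=O)/C=C/c1cc(OCc2ccccc2)c(Oc2c(Br)c(OCc3ccccc3)c3c(c2Br)O[C@H](c2cc(OCc4ccccc4)c(OCc4ccccc4)c(OCc4ccccc4)c2)[C@H](OCc2ccccc2)C3)c(OCc2ccccc2)c1 | intermediate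
14 | (2E)-3-ArL-prop-2-en-1-ol | OC/C=C/c1cc(OCc2ccccc2)c(Oc2c(Br)c(OCc3ccccc3)c3c(c2Br)O[C@H](c2cc(OCc4ccccc4)c(OCc4ccccc4)c(OCc4ccccc4)c2)[C@H](OCc2ccccc2)C3)c(OCc2ccccc2)c1 | intermediate
15 | [(2S,3S)-3-ArL-oxiran-2-yl]methanol | OC[C@@H]1O[C@H]1c1cc(OCc2ccccc2)c(Oc2c(Br)c(OCc3ccccc3)c3c(c2Br)O[C@H](c2cc(OCc4ccccc4)c(OCc4ccccc4)c(OCc4ccccc4)c2)[C@H](OCc2ccccc2)C3)c(OCc2ccccc2)c1 | intermediate
16 | 3,5-bis(benzyloxy)phenol | Oc1cc(OCc2ccccc2)cc(OCc2ccccc2)c1 | starting material
17 | (2S,3R)-3-[3,5-bis(benzyloxy)phenoxy]-3-ArL-propane-1,2-diol | OC[C@H](O)[C@H](Oc2cc(OCc3ccccc3)cc(OCc3ccccc3)c2)c1cc(OCc2ccccc2)c(Oc2c(Br)c(OCc3ccccc3)c3c(c2Br)O[C@H](c2cc(OCc4ccccc4)c(OCc4ccccc4)c(OCc4ccccc4)c2)[C@H](OCc2ccccc2)C3)c(OCc2ccccc2)c1 | intermediate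
18 | (2S,3R)-3-[3,5-bis(benzyloxy)phenoxy]-2-hydroxy-3-ArL-propyl 4-methylbenzenesulfonate | Cc1ccc(cc1)S(=O)(=O)OC[C@H](O)[C@H](Oc2cc(OCc3ccccc3)cc(OCc3ccccc3)c2)c1cc(OCc2ccccc2)c(Oc2c(Br)c(OCc3ccccc3)c3c(c2Br)O[C@H](c2cc(OCc4ccccc4)c(OCc4ccccc4)c(OCc4ccccc4)c2)[C@H](OCc2ccccc2)C3)c(OCc2ccccc2)c1 | intermediate
19 | 1,3-bis(benzyloxy)-5-{(R)-ArL[(2S)-oxiran-2-yl]methoxy}benzene | C1O[C@@H]1[C@H](Oc2cc(OCc3ccccc3)cc(OCc3ccccc3)c2)c1cc(OCc2ccccc2)c(Oc2c(Br)c(OCc3ccccc3)c3c(c2Br)O[C@H](c2cc(OCc4ccccc4)c(OCc4ccccc4)c(OCc4ccccc4)c2)[C@H](OCc2ccccc2)C3)c(OCc2ccccc2)c1 | intermediate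
20 | (2R,3S)-5,7-bis(benzyloxy)-2-ArL-3,4-dihydro-2H-chromen-3-ol | c1ccccc1COc1cc(OCc2ccccc2)c2c(c1)O[C@H](c1cc(OCc3ccccc3)c(Oc4c(Br)c(OCc5ccccc5)c5c(c4Br)O[C@H](c4cc(OCc6ccccc6)c(OCc6ccccc6)c(OCc6ccccc6)c4)[C@H](OCc4ccccc4)C5)c(OCc3ccccc3)c1)[C@@H](O)C2 | intermediate
21 | (2R,3S)-2-[3,5-dihydroxy-4-({(2R,3R)-3,5-dihydroxy-2-(3,4,5-trihydroxyphenyl)-3,4-dihydro-2H-chromen-7-yl}oxy)phenyl]-3,4-dihydro-2H-chromene-3,5,7-triol | Oc1cc(O)c2c(c1)O[C@H](c1cc(O)c(Oc3cc(O)c4c(c3)O[C@H](c3cc(O)c(O)c(O)c3)[C@H](O)C4)c(O)c1)[C@@H](O)C2 | target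

**Count and risks**

Total steps: 17. Longest linear sequence: 14 steps (1 → 2 → 5 → 6 → 7 → 10 → 11 → 12 → 13 → 14 → 15 → 17 → 19 → 20 → 21).

Steps most likely to fail:

1. Step 9. The attacking ring carbon has two bromine atoms meta to it, and the diaryl ether oxygen para to it is weakened by the formyl group of ring B. The closure may therefore lose to Lewis-acid isomerisation of the oxirane to a carbonyl compound, to opening by the fluorinated alcohol, or to intermolecular hydroxyalkylation by the activated aldehyde. Fallback, from 10 back to 11: the arene is made the nucleophile as its phenolate and the electrophile becomes a primary iodide. LiI and AcOH in THF should open the oxirane at CH2 to the iodohydrin F1. t-BuMe2SiOTf and 2,6-lutidine should silylate both hydroxyls to the bis-silyl ether F2. Cs2CO3 in CF3CH2OH (0.005 M, 50 °C) should cleave only the aryl silyl ether, and the phenolate should close the ring by C-alkylation at its single free ortho carbon (6-exo-tet on the primary iodide; O-alkylation would need an eight-membered ring) to give the silyl ether F3. Bu4NF in THF then frees the 3-hydroxyl and gives 11.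

2. Step 8. The oxyphosphonium intermediate sits on an electron-rich benzylic carbon and may ionise, which would erode the inversion and give a threo/erythro mixture; C-alkylation of the phenol and double etherification are further leaks. Fallback, from 1 and 7 back to 10: the aryl ether is made by an SN2 opening of a cis-epoxide, where inversion is enforced. Still–Gennari olefination of 1 [(CF3CH2O)2P(O)CH2CO2Me, KN(SiMe3)2, 18-crown-6, THF, −78 °C] should give the methyl (Z)-enoate F4. i-Bu2AlH reduces it to the (Z)-allylic alcohol F5. Sharpless epoxidation with D-(−)-diisopropyl tartrate should give the cis-epoxy alcohol F6. The phenoxide of 7 (excess 7, Cs2CO3, DMF, 60 °C) should open it at the benzylic carbon with inversion to the threo diol F7. The one-pot sequence MeC(OMe)3/pyridinium tosylate, AcBr, then K2CO3/MeOH closes the terminal oxirane with retention and gives 10.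

3. Step 3. The phenoxide is hindered by two ortho benzyloxy groups and weakened by the para formyl group, so O-arylation may stall while 4 is slowly hydrodebrominated. Fallback, from 4 back to 5: an oxidative copper coupling at room temperature replaces the thermal one. Bromine–lithium exchange on 4 (n-BuLi, THF, −78 °C), B(OiPr)3 and acidic work-up should give the boronic acid F8. Chan–Lam coupling of F8 with 2 (Cu(OAc)2, pyridine, Et3N, 4 Å MS, CH2Cl2, air, rt), a reaction that tolerates phenols with two ortho substituents, then gives 5.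

Further compounds
F1 | step 9 | 3,5-bis(benzyloxy)-4-[2,6-dibromo-3-hydroxy-5-({(1R,2S)-2-hydroxy-3-iodo-1-[3,4,5-tris(benzyloxy)phenyl]propyl}oxy)phenoxy]benzaldehyde | O=Cc1cc(OCc2ccccc2)c(Oc2c(Br)c(O)cc(O[C@H](c3cc(OCc4ccccc4)c(OCc4ccccc4)c(OCc4ccccc4)c3)[C@H](O)CI)c2Br)c(OCc2ccccc2)c1
F2 | step 9 | 3,5-bis(benzyloxy)-4-[2,6-dibromo-3-(tert-butyldimethylsilyloxy)-5-({(1R,2S)-2-(tert-butyldimethylsilyloxy)-3-iodo-1-[3,4,5-tris(benzyloxy)phenyl]propyl}oxy)phenoxy]benzaldehyde | O=Cc1cc(OCc2ccccc2)c(Oc2c(Br)c(O[Si](C)(C)C(C)(C)C)cc(O[C@H](c3cc(OCc4ccccc4)c(OCc4ccccc4)c(OCc4ccccc4)c3)[C@H](O[Si](C)(C)C(C)(C)C)CI)c2Br)c(OCc2ccccc2)c1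
F3 | step 9 | 3,5-bis(benzyloxy)-4-({(2R,3R)-6,8-dibromo-3-(tert-butyldimethylsilyloxy)-5-hydroxy-2-[3,4,5-tris(benzyloxy)phenyl]-3,4-dihydro-2H-chromen-7-yl}oxy)benzaldehyde | O=Cc1cc(OCc2ccccc2)c(Oc2c(Br)c(O)c3c(c2Br)O[C@H](c2cc(OCc4ccccc4)c(OCc4ccccc4)c(OCc4ccccc4)c2)[C@H](O[Si](C)(C)C(C)(C)C)C3)c(OCc2ccccc2)c1
F4 | step 8 | methyl (2Z)-3-[3,4,5-tris(benzyloxy)phenyl]prop-2-enoate | COC(=O)/C=C\c1cc(OCc2ccccc2)c(OCc2ccccc2)c(OCc2ccccc2)c1
F5 | step 8 | (2Z)-3-[3,4,5-tris(benzyloxy)phenyl]prop-2-en-1-ol | OC/C=C\c1cc(OCc2ccccc2)c(OCc2ccccc2)c(OCc2ccccc2)c1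
F6 | step 8 | {(2R,3S)-3-[3,4,5-tris(benzyloxy)phenyl]oxiran-2-yl}methanol | OC[C@H]1O[C@H]1c1cc(OCc2ccccc2)c(OCc2ccccc2)c(OCc2ccccc2)c1
F7 | step 8 | 3,5-bis(benzyloxy)-4-[2,6-dibromo-3-({(1R,2R)-2,3-dihydroxy-1-[3,4,5-tris(benzyloxy)phenyl]propyl}oxy)-5-hydroxyphenoxy]benzaldehyde | O=Cc1cc(OCc2ccccc2)c(Oc2c(Br)c(O)cc(O[C@H](c3cc(OCc4ccccc4)c(OCc4ccccc4)c(OCc4ccccc4)c3)[C@H](O)CO)c2Br)c(OCc2ccccc2)c1
F8 | step 3 | [3,5-bis(prop-2-en-1-yloxy)phenyl]boronic acid | OB(O)c1cc(OCC=C)cc(OCC=C)c1
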